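**Retrosynthetic overview**

1. Numbering: ring B (seven-membered) is C1(side chain)–C2–C3(OH)–C4(=CH2)–C5–C9–C10(OH); ring A (cyclopentene) is C5–C6–C7=C8(CH3)–C9; the side chain is C11(CH3)–C12(OAc)–C13–C14(OH)–C(CH3)=CH2. The route rests on ring A: C5–C6–C7=C8(CH3)–C9, with C4 on C5 and C10 on C9 trans, is (S)-carvone after contraction of its six-membered ring (bond C8–C9 made, carbonyl carbon pushed out as C10), with C5 kept from the chiral pool.
2. Side chain: C14 by CBS reduction; C12–C13 by a Felkin-controlled Mukaiyama aldol on the C12 aldehyde, which comes from aminolysis of a C12→O10 γ-lactone.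
3. Ring B (closed last): Nozaki–Hiyama–Kishi cyclisation C3–C4 between the enol triflate of the C4 methyl ketone and a C3 aldehyde, giving 3-OH and the 4-methylidene together.
4. γ-Lactone (closed second; sets C10, C1, C11): Dreiding–Schmidt allylation of the C10 aldehyde by a (Z)-2-(bromomethyl)pent-2-enoate (bond C1–C10), then conjugate reduction.
5. Ring A (closed first): Favorskii contraction of the trans-dibromide of the ketal-protected carvone enone to the trans methyl cyclopentenecarboxylate.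

Key step: step 4

Remark: the target is taken as drawn, (1R,3S,5S,9R,10S,11S,12S,14R) in the numbering above, with a trans-fused hydroazulene; compounds 11, 13 and 27 and all reagents are taken as purchasable.

**Route**

Step 1
Reactants: 1 (S)-carvone
Product: 2 (5S)-5-acetyl-2-methylcyclohex-2-en-1-one
Conditions: O3, CH2Cl2/MeOH, −78 °C (indicator end point); Me2S, −78 °C → rt
Reagents that add atoms: ozone, [O-][O+]=O
Why: Ozonolysis with reductive work-up takes the electron-rich 1,1-disubstituted isopropenyl alkene far faster than the electron-poor enone alkene when ozone is dosed to an indicator end point, and the C5 stereocentre is not involved.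

Step 2
Reactants: 2 (5S)-5-acetyl-2-methylcyclohex-2-en-1-one; 3 ethylene glycol
Product: 4 (5S)-2-methyl-5-(2-methyl-1,3-dioxolan-2-yl)cyclohex-2-en-1-one
Conditions: p-TsOH (cat.), benzene, reflux, Dean–Stark
Reagents that add atoms: none
Why: Acid-catalysed ketalisation with azeotropic water removal protects the saturated methyl ketone selectively, because the conjugated enone carbonyl is much less electrophilic, and so keeps the future C4 at the ketone level through the bromination and the base step.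

Step 3
Reactants: 4 (5S)-2-methyl-5-(2-methyl-1,3-dioxolan-2-yl)cyclohex-2-en-1-one
Product: 5 (2S,3S,5R)-2,3-dibromo-2-methyl-5-(2-methyl-1,3-dioxolan-2-yl)cyclohexan-1-one
Conditions: Br2, CH2Cl2, −20 → 0 °C, dark; used crude
Reagents that add atoms: bromine, BrBr
Why: Electrophilic anti addition of bromine to the enone alkene should give the trans-diaxial dibromide of the chair that keeps the C5 substituent equatorial (2S,3S), and since both C–Br centres are erased in step 4 their configuration is not critical.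

Step 4
Reactants: 5 (2S,3S,5R)-2,3-dibromo-2-methyl-5-(2-methyl-1,3-dioxolan-2-yl)cyclohexan-1-one
Product: 8 methyl (1R,5S)-2-methyl-5-(2-methyl-1,3-dioxolan-2-yl)cyclopent-2-ene-1-carboxylate, via bromocyclopropanone 6 (not isolated), via cis ester 7 (not isolated)
Conditions: NaOMe (3 equiv), MeOH, 0 °C → rt
Reagents that add atoms: sodium methoxide, [Na+].[O-]C
Why: Favorskii ring contraction: methoxide enolises the ketone toward its CH2 (future C9), the enolate carbon displaces the tertiary α-bromide to make the C8–C9 bond of bicyclo[3.1.0]hexan-6-one 6, and methoxide then adds to the strained carbonyl (future C10), whose bond to C8 breaks together with loss of the β-bromide, so that the alkene appears regiospecifically at C7=C8 and C10 leaves the ring as a methyl ester on C9. The closest known reaction type is the Favorskii rearrangement of α,β-dibromo ketones to β,γ-unsaturated esters, which is established for terpene-derived cyclohexanone dibromides. Ring A is closed by that 3-exo-tet attack of the enolate carbon on the C–Br carbon (inversion at C8), and the three-membered ring is opened again in the same flask. The one new stereocentre is C9: the cyclopropanone path puts the ester cis to the C5 dioxolanyl group (7) because the bridge forms on the face opposite the axial bromide, and the same methoxide then epimerises this α-ester centre to the trans isomer 8 (1R), which is favoured because it removes the vicinal cis interaction with the quaternary ketal carbon. The step needs the trans ester with the alkene kept at C7=C8; the bulky chiral-pool substituent on C5 secures the first, and the second relies on reprotonation of the ester enolate at C9 being faster than at C7, so the reaction is stopped as soon as 7 is consumed.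

Step 5
Reactants: 8 methyl (1R,5S)-2-methyl-5-(2-methyl-1,3-dioxolan-2-yl)cyclopent-2-ene-1-carboxylate
Product: 9 [(1R,5S)-2-methyl-5-(2-methyl-1,3-dioxolan-2-yl)cyclopent-2-en-1-yl]methanol
Conditions: LiAlH4, THF, 0 °C
Reagents that add atoms: none
Why: Hydride reduction of the ester to the primary alcohol is non-equilibrating, so the trans C5/C9 relationship, the ketal and the C7=C8 alkene are carried through unchanged.

Step 6
Reactants: 9 [(1R,5S)-2-methyl-5-(2-methyl-1,3-dioxolan-2-yl)cyclopent-2-en-1-yl]methanol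
Product: 10 (1R,5S)-2-methyl-5-(2-methyl-1,3-dioxolan-2-yl)cyclopent-2-ene-1-carbaldehyde
Conditions: Dess–Martin periodinane, NaHCO3, CH2Cl2, 0 °C → rt; used at once
Reagents that add atoms: none
Why: Buffered Dess–Martin oxidation gives the β,γ-unsaturated aldehyde under neutral conditions that neither epimerise C9 nor move the alkene into conjugation.

Step 7
Reactants: 11 3-[(4-methoxybenzyl)oxy]propan-1-ol
Product: 12 3-[(4-methoxybenzyl)oxy]propanal
Conditions: Dess–Martin periodinane, CH2Cl2, rt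
Reagents that add atoms: none
Why: Dess–Martin oxidation of a primary alcohol to the aldehyde leaves the p-methoxybenzyl ether untouched.

Step 8
Reactants: 12 3-[(4-methoxybenzyl)oxy]propanal; 13 methyl acrylate
Product: 14 methyl 3-hydroxy-5-[(4-methoxybenzyl)oxy]-2-methylidenepentanoate (racemic)
Conditions: DABCO (1 equiv), excess 13, MeOH, rt, several days
Reagents that add atoms: none
Why: Morita–Baylis–Hillman reaction of the unhindered aldehyde with methyl acrylate gives the α-methylene-β-hydroxy ester, and its carbinol centre needs no control because it is removed by the allylic transposition in step 9.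

Step 9
Reactants: 14 methyl 3-hydroxy-5-[(4-methoxybenzyl)oxy]-2-methylidenepentanoate
Product: 15 methyl (2Z)-2-(bromomethyl)-5-[(4-methoxybenzyl)oxy]pent-2-enoate
Conditions: NBS, Me2S, CH2Cl2, 0 °C → rt
Reagents that add atoms: N-bromosuccinimide, O=C1CCC(=O)N1Br
Why: Bromodimethylsulfonium activation of the allylic alcohol and SN2′ return of bromide (Corey–Kim-type bromination of a Baylis–Hillman adduct) gives the rearranged primary allylic bromide as the thermodynamically preferred Z isomer, in which the alkyl chain is trans to the ester.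

Step 10
Reactants: 10 (1R,5S)-2-methyl-5-(2-methyl-1,3-dioxolan-2-yl)cyclopent-2-ene-1-carbaldehyde; 15 methyl (2Z)-2-(bromomethyl)-5-[(4-methoxybenzyl)oxy]pent-2-enoate
Product: 17 (4R,5S)-4-{2-[(4-methoxybenzyl)oxy]ethyl}-3-methylidene-5-[(1R,5S)-2-methyl-5-(2-methyl-1,3-dioxolan-2-yl)cyclopent-2-en-1-yl]oxolan-2-one, via hydroxy ester 16 (not isolated)
Conditions: Zn dust (TMSCl-activated), THF, 45 °C; aq. NH4Cl
Reagents that add atoms: none
Why: In this Dreiding–Schmidt reaction the 2-(methoxycarbonyl)allylzinc reagent adds through its γ-carbon (C1) in a Zimmerman–Traxler chair with the C2 chain axial, which gives the syn adduct 16 that lactonises in the flask to the cis-4,5-disubstituted α-methylene lactone, while the C10 face should be chosen by approach anti to the alkenyl carbon C8 with H9 turned toward the axial C2 chain (syn-pentane avoidance, as for Z-crotylmetal additions to α-branched aldehydes), which sets 1R and 10S.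

Step 11
Reactants: 17 (4R,5S)-4-{2-[(4-methoxybenzyl)oxy]ethyl}-3-methylidene-5-[(1R,5S)-2-methyl-5-(2-methyl-1,3-dioxolan-2-yl)cyclopent-2-en-1-yl]oxolan-2-one
Product: 18 (3S,4R,5S)-4-{2-[(4-methoxybenzyl)oxy]ethyl}-3-methyl-5-[(1R,5S)-2-methyl-5-(2-methyl-1,3-dioxolan-2-yl)cyclopent-2-en-1-yl]oxolan-2-one (all-cis)
Conditions: LiBH(s-Bu)3 (L-Selectride), THF, −78 °C; then AcOH in THF, −78 °C
Reagents that add atoms: none
Why: Conjugate hydride addition to the exocyclic methylene gives the lactone enolate, and irreversible kinetic protonation at −78 °C from the face opposite the two cis substituents on C1 and C10 puts the new C11 methyl on their side (11S, the all-cis and less stable epimer, hence the cold acidic quench).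

Step 12
Reactants: 18 (3S,4R,5S)-4-{2-[(4-methoxybenzyl)oxy]ethyl}-3-methyl-5-[(1R,5S)-2-methyl-5-(2-methyl-1,3-dioxolan-2-yl)cyclopent-2-en-1-yl]oxolan-2-one
Product: 19 (3S,4R,5S)-5-[(1R,5S)-5-acetyl-2-methylcyclopent-2-en-1-yl]-4-{2-[(4-methoxybenzyl)oxy]ethyl}-3-methyloxolan-2-one
Conditions: PPTS, acetone/H2O, 55 °C
Reagents that add atoms: water, O
Why: Acid-catalysed hydrolysis (transketalisation to acetone) of the dioxolane unmasks the C4 methyl ketone, while the lactone and the p-methoxybenzyl ether survive and the non-enolising medium keeps C11 and C5 intact.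

Step 13
Reactants: 19 (3S,4R,5S)-5-[(1R,5S)-5-acetyl-2-methylcyclopent-2-en-1-yl]-4-{2-[(4-methoxybenzyl)oxy]ethyl}-3-methyloxolan-2-one
Product: 20 1-[(1S,2R)-2-[(2S,3R,4S)-3-{2-[(4-methoxybenzyl)oxy]ethyl}-4-methyl-5-oxooxolan-2-yl]-3-methylcyclopent-3-en-1-yl]ethenyl trifluoromethanesulfonate
Conditions: KN(SiMe3)2 (1.05 equiv), THF, −78 °C; then PhNTf2, −78 → 0 °C
Reagents that add atoms: N-phenylbis(trifluoromethanesulfonimide), O=S(=O)(N(c1ccccc1)S(=O)(=O)C(F)(F)F)C(F)(F)F
Why: Kinetic deprotonation of the methyl ketone is fastest at the unhindered CH3, ahead of the C5 methine and the hindered tertiary lactone α-CH, and O-sulfonylation of that enolate gives the terminal enol triflate in which the former methyl carbon has become the 4-methylidene carbon.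

Step 14
Reactants: 20 enol triflate with p-methoxybenzyl ether (name as in step 13)
Product: 21 1-[(1S,2R)-2-[(2S,3R,4S)-3-(2-hydroxyethyl)-4-methyl-5-oxooxolan-2-yl]-3-methylcyclopent-3-en-1-yl]ethenyl trifluoromethanesulfonate
Conditions: DDQ, CH2Cl2/pH 7 buffer, 0 °C → rt
Reagents that add atoms: none
Why: Oxidative cleavage of the p-methoxybenzyl ether with DDQ through the benzylic oxocarbenium ion is selective for the electron-rich arene and spares the trisubstituted alkene, the enol triflate and the lactone.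

Step 15
Reactants: 21 1-[(1S,2R)-2-[(2S,3R,4S)-3-(2-hydroxyethyl)-4-methyl-5-oxooxolan-2-yl]-3-methylcyclopent-3-en-1-yl]ethenyl trifluoromethanesulfonate
Product: 22 1-[(1S,2R)-3-methyl-2-[(2S,3R,4S)-4-methyl-5-oxo-3-(2-oxoethyl)oxolan-2-yl]cyclopent-3-en-1-yl]ethenyl trifluoromethanesulfonate
Conditions: Dess–Martin periodinane, NaHCO3, CH2Cl2, 0 °C → rt
Reagents that add atoms: none
Why: Neutral Dess–Martin oxidation of the primary alcohol gives the C3 aldehyde without disturbing the enol triflate or the C11 centre.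

Step 16
Reactants: 22 1-[(1S,2R)-3-methyl-2-[(2S,3R,4S)-4-methyl-5-oxo-3-(2-oxoethyl)oxolan-2-yl]cyclopent-3-en-1-yl]ethenyl trifluoromethanesulfonate
Product: 23 (3S,3aR,5S,6aS,9aR,9bS)-5-hydroxy-3,9-dimethyl-6-methylidene-3a,4,5,6,6a,7,9a,9b-octahydroazuleno[4,5-b]furan-2(3H)-one
Conditions: CrCl2 (8 equiv), NiCl2 (2 mol%), DMF, rt, slow addition to 2 mM
Reagents that add atoms: none
Why: In this intramolecular Nozaki–Hiyama–Kishi reaction zerovalent nickel inserts into the alkenyl triflate, transmetalation gives an alkenyl species of trivalent chromium that adds only to the aldehyde, and ring B closes at C3–C4 with the 3-hydroxy-4-methylidene unit formed in one operation, the chromium alkoxide being expected in the pseudo-equatorial site of the chair-like closure, which corresponds to 3S (3-OH cis to H5).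

Step 17
Reactants: 23 (3S,3aR,5S,6aS,9aR,9bS)-5-hydroxy-3,9-dimethyl-6-methylidene-3a,4,5,6,6a,7,9a,9b-octahydroazuleno[4,5-b]furan-2(3H)-one
Product: 24 (2S)-2-[(3aR,4S,5R,7S,8aS)-4,7-dihydroxy-3-methyl-8-methylidene-1,3a,4,5,6,7,8,8a-octahydroazulen-5-yl]-N-methoxy-N-methylpropanamide
Conditions: MeNH(OMe), AlMe3, CH2Cl2, 0 °C → rt; used crude
Reagents that add atoms: N,O-dimethylhydroxylamine, CNOC
Why: Weinreb aminolysis with the dimethylaluminium amide opens the γ-lactone under Lewis-acidic, non-basic conditions (the free 3-OH is carried as its aluminium alkoxide), so the all-cis C11 centre is not enolised and the 10-OH is released.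

Step 18
Reactants: 24 (2S)-2-[(3aR,4S,5R,7S,8aS)-4,7-dihydroxy-3-methyl-8-methylidene-1,3a,4,5,6,7,8,8a-octahydroazulen-5-yl]-N-methoxy-N-methylpropanamide
Product: 25 (2S)-2-[(3aR,4S,5R,7S,8aS)-4,7-bis(tert-butyldimethylsilyloxy)-3-methyl-8-methylidene-1,3a,4,5,6,7,8,8a-octahydroazulen-5-yl]-N-methoxy-N-methylpropanamide
Conditions: TBSOTf (3 equiv), 2,6-lutidine, CH2Cl2, −78 → 0 °C
Reagents that add atoms: tert-butyldimethylsilyl trifluoromethanesulfonate, CC(C)(C)[Si](C)(C)OS(=O)(=O)C(F)(F)F
Why: Silylation with the silyl triflate and a hindered base caps both the allylic 3-OH and the hindered 10-OH and thereby blocks re-lactonisation of the γ-hydroxy amide.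

Step 19
Reactants: 25 bis-silyl Weinreb amide (name as in step 18)
Product: 26 (2S)-2-[(3aR,4S,5R,7S,8aS)-4,7-bis(tert-butyldimethylsilyloxy)-3-methyl-8-methylidene-1,3a,4,5,6,7,8,8a-octahydroazulen-5-yl]propanal
Conditions: i-Bu2AlH, THF, −78 °C; used at once
Reagents that add atoms: none
Why: Reduction of the Weinreb amide by diisobutylaluminium hydride stops at the chelated hemiaminal, which releases the aldehyde only on work-up, so over-reduction is avoided and the α-stereocentre C11 is kept.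

Step 20
Reactants: 27 3-methylbut-3-en-2-one
Product: 28 trimethyl[(3-methylbuta-1,3-dien-2-yl)oxy]silane
Conditions: TMSOTf, Et3N, Et2O, 0 °C; distilled
Reagents that add atoms: trimethylsilyl trifluoromethanesulfonate, C[Si](C)(C)OS(=O)(=O)C(F)(F)F
Why: Soft enolisation and O-silylation of a ketone that can enolise only toward its methyl group gives the silyl enol ether needed for the Mukaiyama aldol.

Step 21
Reactants: 26 (2S)-2-[bis(silyloxy)azulen-5-yl]propanal (name as in step 19); 28 trimethyl[(3-methylbuta-1,3-dien-2-yl)oxy]silane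
Product: 29 (5S,6S)-6-[(3aR,4S,5R,7S,8aS)-4,7-bis(tert-butyldimethylsilyloxy)-3-methyl-8-methylidene-1,3a,4,5,6,7,8,8a-octahydroazulen-5-yl]-5-hydroxy-2-methylhept-1-en-3-one
Conditions: BF3·OEt2, CH2Cl2, −78 °C; aq. NaHCO3
Reagents that add atoms: none
Why: The Mukaiyama aldol addition runs through an open transition state and follows the Felkin–Anh model for the α-methyl aldehyde (attack anti to the ring carbon C1), which gives the 11,12-syn adduct and hence 12S, and the non-chelating Lewis acid ignores the remote silyl ethers.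

Step 22
Reactants: 29 β-hydroxy enone (name as in step 21)
Product: 30 (2S,3S)-2-[(3aR,4S,5R,7S,8aS)-4,7-bis(tert-butyldimethylsilyloxy)-3-methyl-8-methylidene-1,3a,4,5,6,7,8,8a-octahydroazulen-5-yl]-6-methyl-5-oxohept-6-en-3-yl acetate
Conditions: Ac2O, pyridine, DMAP (cat.), CH2Cl2, 0 °C
Reagents that add atoms: acetic anhydride, CC(=O)OC(C)=O
Why: Nucleophile-catalysed acylation of the secondary 12-OH at low temperature with only a weak amine base should be faster than elimination of the resulting β-acetoxy ketone.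

Step 23
Reactants: 30 β-acetoxy enone (name as in step 22)
Product: 31 (2S,3S,5R)-2-[(3aR,4S,5R,7S,8aS)-4,7-bis(tert-butyldimethylsilyloxy)-3-methyl-8-methylidene-1,3a,4,5,6,7,8,8a-octahydroazulen-5-yl]-5-hydroxy-6-methylhept-6-en-3-yl acetate
Conditions: (S)-2-methyl-CBS-oxazaborolidine (0.5 equiv), catecholborane, toluene, −78 °C
Reagents that add atoms: none
Why: Corey–Bakshi–Shibata reduction of the isopropenyl ketone is reagent-controlled, with the α-branched alkenyl group as the large substituent so that the (S)-catalyst gives 14R, and catecholborane at this temperature neither hydroborates the three alkenes nor reduces the acetate.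

Step 24
Reactants: 31 bis-silyl ether of the target (name as in step 23)
Product: 32 (2S,3S,5R)-5-hydroxy-2-[(3aR,4S,5R,7S,8aS)-4,7-dihydroxy-3-methyl-8-methylidene-1,3a,4,5,6,7,8,8a-octahydroazulen-5-yl]-6-methylhept-6-en-3-yl acetate (CNP0281601.4)
Conditions: HF·pyridine, pyridine, THF, 0 °C → rt
Reagents that add atoms: none
Why: Buffered acidic fluoride desilylation cleaves both secondary silyl ethers, and the mildly acidic medium suppresses base-mediated migration of the 12-acetate to the 14-OH or 10-OH.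

**Compound list**

1 | (S)-carvone | CC1=CC[C@@H](CC1=O)C(C)=C | starting material
2 | (5S)-5-acetyl-2-methylcyclohex-2-en-1-one | CC1=CC[C@@H](CC1=O)C(C)=O | intermediate
3 | ethylene glycol | OCCO | starting material
4 | (5S)-2-methyl-5-(2-methyl-1,3-dioxolan-2-yl)cyclohex-2-en-1-one | CC1=CC[C@@H](CC1=O)C2(C)OCCO2 | intermediate
5 | (2S,3S,5R)-2,3-dibromo-2-methyl-5-(2-methyl-1,3-dioxolan-2-yl)cyclohexan-1-one | C[C@@]1(Br)[C@@H](Br)C[C@@H](CC1=O)C2(C)OCCO2 | intermediate
6 | 2-bromo-1-methyl-4-(2-methyl-1,3-dioxolan-2-yl)bicyclo[3.1.0]hexan-6-one (carbonyl bridge cis to the dioxolanyl group, bromine trans to both) | C[C@@]12[C@@H](Br)C[C@H](C3(C)OCCO3)[C@@H]1C2=O | intermediate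
7 | methyl (1S,5S)-2-methyl-5-(2-methyl-1,3-dioxolan-2-yl)cyclopent-2-ene-1-carboxylate (cis ester) | COC(=O)[C@@H]1C(C)=CC[C@@H]1C2(C)OCCO2 | intermediate
8 | methyl (1R,5S)-2-methyl-5-(2-methyl-1,3-dioxolan-2-yl)cyclopent-2-ene-1-carboxylate (trans ester) | COC(=O)[C@H]1C(C)=CC[C@@H]1C2(C)OCCO2 | intermediate
9 | [(1R,5S)-2-methyl-5-(2-methyl-1,3-dioxolan-2-yl)cyclopent-2-en-1-yl]methanol | OC[C@H]1C(C)=CC[C@@H]1C2(C)OCCO2 | intermediate
10 | (1R,5S)-2-methyl-5-(2-methyl-1,3-dioxolan-2-yl)cyclopent-2-ene-1-carbaldehyde | O=C[C@H]1C(C)=CC[C@@H]1C2(C)OCCO2 | intermediate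
11 | 3-[(4-methoxybenzyl)oxy]propan-1-ol | COc1ccc(COCCCO)cc1 | starting material
12 | 3-[(4-methoxybenzyl)oxy]propanal | COc1ccc(COCCC=O)cc1 | intermediate
13 | methyl acrylate | C=CC(=O)OC | starting material
14 | methyl 3-hydroxy-5-[(4-methoxybenzyl)oxy]-2-methylidenepentanoate (racemic) | COC(=O)C(=C)C(O)CCOCc1ccc(OC)cc1 | intermediate
15 | methyl (2Z)-2-(bromomethyl)-5-[(4-methoxybenzyl)oxy]pent-2-enoate | COC(=O)/C(CBr)=C/CCOCc1ccc(OC)cc1 | intermediate
16 | methyl (3R,4S)-4-hydroxy-3-{2-[(4-methoxybenzyl)oxy]ethyl}-2-methylidene-4-[(1R,5S)-2-methyl-5-(2-methyl-1,3-dioxolan-2-yl)cyclopent-2-en-1-yl]butanoate | COC(=O)C(=C)[C@@H](CCOCc1ccc(OC)cc1)[C@H](O)[C@H]1C(C)=CC[C@@H]1C2(C)OCCO2 | intermediate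
17 | (4R,5S)-4-{2-[(4-methoxybenzyl)oxy]ethyl}-3-methylidene-5-[(1R,5S)-2-methyl-5-(2-methyl-1,3-dioxolan-2-yl)cyclopent-2-en-1-yl]oxolan-2-one | O=C1O[C@H]([C@H]2C(C)=CC[C@@H]2C3(C)OCCO3)[C@H](CCOCc2ccc(OC)cc2)C1=C | intermediate
18 | (3S,4R,5S)-4-{2-[(4-methoxybenzyl)oxy]ethyl}-3-methyl-5-[(1R,5S)-2-methyl-5-(2-methyl-1,3-dioxolan-2-yl)cyclopent-2-en-1-yl]oxolan-2-one | O=C1O[C@H]([C@H]2C(C)=CC[C@@H]2C3(C)OCCO3)[C@H](CCOCc2ccc(OC)cc2)[C@@H]1C | intermediate
19 | (3S,4R,5S)-5-[(1R,5S)-5-acetyl-2-methylcyclopent-2-en-1-yl]-4-{2-[(4-methoxybenzyl)oxy]ethyl}-3-methyloxolan-2-one | O=C1O[C@H]([C@H]2C(C)=CC[C@@H]2C(C)=O)[C@H](CCOCc2ccc(OC)cc2)[C@@H]1C | intermediate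
20 | 1-[(1S,2R)-2-[(2S,3R,4S)-3-{2-[(4-methoxybenzyl)oxy]ethyl}-4-methyl-5-oxooxolan-2-yl]-3-methylcyclopent-3-en-1-yl]ethenyl trifluoromethanesulfonate | O=C1O[C@H]([C@H]2C(C)=CC[C@@H]2C(=C)OS(=O)(=O)C(F)(F)F)[C@H](CCOCc2ccc(OC)cc2)[C@@H]1C | intermediate
21 | 1-[(1S,2R)-2-[(2S,3R,4S)-3-(2-hydroxyethyl)-4-methyl-5-oxooxolan-2-yl]-3-methylcyclopent-3-en-1-yl]ethenyl trifluoromethanesulfonate | O=C1O[C@H]([C@H]2C(C)=CC[C@@H]2C(=C)OS(=O)(=O)C(F)(F)F)[C@H](CCO)[C@@H]1C | intermediate
22 | 1-[(1S,2R)-3-methyl-2-[(2S,3R,4S)-4-methyl-5-oxo-3-(2-oxoethyl)oxolan-2-yl]cyclopent-3-en-1-yl]ethenyl trifluoromethanesulfonate | O=C1O[C@H]([C@H]2C(C)=CC[C@@H]2C(=C)OS(=O)(=O)C(F)(F)F)[C@H](CC=O)[C@@H]1C | intermediate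
23 | (3S,3aR,5S,6aS,9aR,9bS)-5-hydroxy-3,9-dimethyl-6-methylidene-3a,4,5,6,6a,7,9a,9b-octahydroazuleno[4,5-b]furan-2(3H)-one | O=C1O[C@@H]2[C@H]3C(C)=CC[C@@H]3C(=C)[C@@H](O)C[C@@H]2[C@@H]1C | intermediate
24 | (2S)-2-[(3aR,4S,5R,7S,8aS)-4,7-dihydroxy-3-methyl-8-methylidene-1,3a,4,5,6,7,8,8a-octahydroazulen-5-yl]-N-methoxy-N-methylpropanamide | CON(C)C(=O)[C@@H](C)[C@H]1C[C@H](O)C(=C)[C@H]2CC=C(C)[C@@H]2[C@H]1O | intermediate
25 | (2S)-2-[(3aR,4S,5R,7S,8aS)-4,7-bis(tert-butyldimethylsilyloxy)-3-methyl-8-methylidene-1,3a,4,5,6,7,8,8a-octahydroazulen-5-yl]-N-methoxy-N-methylpropanamide | CON(C)C(=O)[C@@H](C)[C@H]1C[C@H](O[Si](C)(C)C(C)(C)C)C(=C)[C@H]2CC=C(C)[C@@H]2[C@H]1O[Si](C)(C)C(C)(C)C | intermediate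
26 | (2S)-2-[(3aR,4S,5R,7S,8aS)-4,7-bis(tert-butyldimethylsilyloxy)-3-methyl-8-methylidene-1,3a,4,5,6,7,8,8a-octahydroazulen-5-yl]propanal | O=C[C@@H](C)[C@H]1C[C@H](O[Si](C)(C)C(C)(C)C)C(=C)[C@H]2CC=C(C)[C@@H]2[C@H]1O[Si](C)(C)C(C)(C)C | intermediate
27 | 3-methylbut-3-en-2-one | CC(=O)C(C)=C | starting material
28 | trimethyl[(3-methylbuta-1,3-dien-2-yl)oxy]silane | C=C(O[Si](C)(C)C)C(C)=C | intermediate
29 | (5S,6S)-6-[(3aR,4S,5R,7S,8aS)-4,7-bis(tert-butyldimethylsilyloxy)-3-methyl-8-methylidene-1,3a,4,5,6,7,8,8a-octahydroazulen-5-yl]-5-hydroxy-2-methylhept-1-en-3-one | C=C(C)C(=O)C[C@H](O)[C@@H](C)[C@H]1C[C@H](O[Si](C)(C)C(C)(C)C)C(=C)[C@H]2CC=C(C)[C@@H]2[C@H]1O[Si](C)(C)C(C)(C)C | intermediate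
30 | (2S,3S)-2-[(3aR,4S,5R,7S,8aS)-4,7-bis(tert-butyldimethylsilyloxy)-3-methyl-8-methylidene-1,3a,4,5,6,7,8,8a-octahydroazulen-5-yl]-6-methyl-5-oxohept-6-en-3-yl acetate | C=C(C)C(=O)C[C@H](OC(C)=O)[C@@H](C)[C@H]1C[C@H](O[Si](C)(C)C(C)(C)C)C(=C)[C@H]2CC=C(C)[C@@H]2[C@H]1O[Si](C)(C)C(C)(C)C | intermediate
31 | (2S,3S,5R)-2-[(3aR,4S,5R,7S,8aS)-4,7-bis(tert-butyldimethylsilyloxy)-3-methyl-8-methylidene-1,3a,4,5,6,7,8,8a-octahydroazulen-5-yl]-5-hydroxy-6-methylhept-6-en-3-yl acetate | C=C(C)[C@H](O)C[C@H](OC(C)=O)[C@@H](C)[C@H]1C[C@H](O[Si](C)(C)C(C)(C)C)C(=C)[C@H]2CC=C(C)[C@@H]2[C@H]1O[Si](C)(C)C(C)(C)C | intermediate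
32 | (2S,3S,5R)-5-hydroxy-2-[(3aR,4S,5R,7S,8aS)-4,7-dihydroxy-3-methyl-8-methylidene-1,3a,4,5,6,7,8,8a-octahydroazulen-5-yl]-6-methylhept-6-en-3-yl acetate | C=C(C)[C@H](O)C[C@H](OC(C)=O)[C@@H](C)[C@H]1C[C@H](O)C(=C)[C@H]2CC=C(C)[C@@H]2[C@H]1O | target

**Step count and risks**

Total step count: 24. Longest linear sequence: 20 steps from (S)-carvone (steps 1–6, 10–19, 21–24).

Steps most likely to fail:

Step 10. The closed transition state secures the 1,10-syn relationship but not its sense relative to C9, so facial selection at C10 may be low or reversed; the β,γ-unsaturated aldehyde may also epimerise at C9 on the zinc surface before it is consumed. The fallback sets out from bromide 15 (with aldehyde 10) and comes back at lactone 17. Bromide 15 is borylated with B2pin2 under Pd2(dba)3 catalysis to methyl (2E)-5-[(4-methoxybenzyl)oxy]-2-[(4,4,5,5-tetramethyl-1,3,2-dioxaborolan-2-yl)methyl]pent-2-enoate F1. F1 is then added to 10 under a chiral BINOL-derived phosphoric acid, so that the catalyst enantiomer, not the aldehyde, decides the C10 face while the closed chair still gives the syn adduct. The hydroxy ester 16 is isolated and closed to 17 with PPTS.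

Step 16. The alkenylmetal may be protonated before it reaches the aldehyde, and the closure may show poor facial selectivity at C3. The fallback sets out from aldehyde 22 and comes back at 23. The cyclisation is run for conversion only, and the crude alcohols, (3S,3aR,5R,6aS,9aR,9bS)-5-hydroxy-3,9-dimethyl-6-methylidene-3a,4,5,6,6a,7,9a,9b-octahydroazuleno[4,5-b]furan-2(3H)-one F2 together with 23, are oxidised with MnO2 to the exocyclic enone (3S,3aR,6aS,9aR,9bS)-3,9-dimethyl-6-methylidene-3a,4,6,6a,7,9a,9b-heptahydroazuleno[4,5-b]furan-2,5(3H)-dione F3. F3 is reduced with catecholborane and (R)-2-methyl-CBS-oxazaborolidine, where the catalyst, with the methylidene-bearing C4 as the large group, fixes 3S.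

Step 17. The hindered all-cis lactone may open incompletely, the γ-hydroxy amide may re-close before it is silylated, and C11 may enolise if the aminolysis is forced. The fallback sets out from 23 and comes back at aldehyde 26. LiAlH4 reduces 23 to the triol (2S)-2-[(3aR,4S,5R,7S,8aS)-4,7-dihydroxy-3-methyl-8-methylidene-1,3a,4,5,6,7,8,8a-octahydroazulen-5-yl]propan-1-ol F4. TBSOTf/2,6-lutidine gives the tris(tert-butyldimethylsilyl) ether of this triol F5. HF·pyridine in pyridine/THF at 0 °C removes only the primary silyl group to give (2S)-2-[(3aR,4S,5R,7S,8aS)-4,7-bis(tert-butyldimethylsilyloxy)-3-methyl-8-methylidene-1,3a,4,5,6,7,8,8a-octahydroazulen-5-yl]propan-1-ol F6, and Dess–Martin oxidation of F6 gives 26.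

Further compounds
F1 | step 10 | methyl (2E)-5-[(4-methoxybenzyl)oxy]-2-[(4,4,5,5-tetramethyl-1,3,2-dioxaborolan-2-yl)methyl]pent-2-enoate | COC(=O)/C(CB1OC(C)(C)C(C)(C)O1)=C/CCOCc1ccc(OC)cc1
F2 | step 16 | (3S,3aR,5R,6aS,9aR,9bS)-5-hydroxy-3,9-dimethyl-6-methylidene-3a,4,5,6,6a,7,9a,9b-octahydroazuleno[4,5-b]furan-2(3H)-one | O=C1O[C@@H]2[C@H]3C(C)=CC[C@@H]3C(=C)[C@H](O)C[C@@H]2[C@@H]1C
F3 | step 16 | (3S,3aR,6aS,9aR,9bS)-3,9-dimethyl-6-methylidene-3a,4,6,6a,7,9a,9b-heptahydroazuleno[4,5-b]furan-2,5(3H)-dione | O=C1O[C@@H]2[C@H]3C(C)=CC[C@@H]3C(=C)C(=O)C[C@@H]2[C@@H]1C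
F4 | step 17 | (2S)-2-[(3aR,4S,5R,7S,8aS)-4,7-dihydroxy-3-methyl-8-methylidene-1,3a,4,5,6,7,8,8a-octahydroazulen-5-yl]propan-1-ol | OC[C@@H](C)[C@H]1C[C@H](O)C(=C)[C@H]2CC=C(C)[C@@H]2[C@H]1O
F5 | step 17 | tris(tert-butyldimethylsilyl) ether of F4 | CC(C)(C)[Si](C)(C)OC[C@@H](C)[C@H]1C[C@H](O[Si](C)(C)C(C)(C)C)C(=C)[C@H]2CC=C(C)[C@@H]2[C@H]1O[Si](C)(C)C(C)(C)C
F6 | step 17 | (2S)-2-[(3aR,4S,5R,7S,8aS)-4,7-bis(tert-butyldimethylsilyloxy)-3-methyl-8-methylidene-1,3a,4,5,6,7,8,8a-octahydroazulen-5-yl]propan-1-ol | OC[C@@H](C)[C@H]1C[C@H](O[Si](C)(C)C(C)(C)C)C(=C)[C@H]2CC=C(C)[C@@H]2[C@H]1O[Si](C)(C)C(C)(C)C
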